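**Retrosynthetic overview**

1. The target is reached by desilylation/acetylation and catalyst-controlled hydrogenation (C13) of an oxocene, which is closed by ring-closing metathesis (C13=C14) between an 8α-O-allyl ether and a C13 methylene group on the C9 side chain.
2. C8 (O α, CH3 β) comes from a C8 ketone by methylenation, α-face epoxidation and hydride opening; the side chain C11–C13/C16 comes from a Sakurai addition to a 9-methylene-8-ketone.
3. Ring A and the C9 handle come from a one-flask [3+3] annulation of (1R,5R)-verbenone (C4–C10, C18–C20) with allyltrimethylsilane (C1–C3): conjugate allylation makes C1–C10, the enolate is thiomethylated at C9, and Lewis acid opening of the cyclobutane gives the C4 cation that closes C3–C4.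
4. Enabling feature: on ring B the quaternary C10 (bearing C20) and the gem-dimethyl carbon C4 both sit on C5, and C8 is oxygenated. With one extra bond C4–C7 this is verbenone (cyclobutane C4–C5–C6–C7, enone O=C8–C9=C10), so the enone accepts C1 at C10 and the strained C4–C7 bond, α to the C8 carbonyl, then ionises to the C4 cation that takes C3.
5. Ring order: ring B (bought, carrying the temporary cyclobutane) → ring A (key step) → oxocane (metathesis). Stereochemistry is relayed from the bought bridgehead C5 to C10, C9 and C8 by substrate control; C13 is set by catalyst.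

Key step: step 1

Remark: locants are labdane locants (ring A C1–C5 and C10, ring B C5–C10, chain C11–C16, methyls C17–C20); α is the face of H-5, β the face of C-20; the target is read as (5S,8R,9R,10S,13R)-8α,15-epoxylabdan-16-yl acetate, and (1R,5R)-(+)-verbenone is taken as a catalogue compound.

**Route**

Step 1
Reactants: 1 (1R,5R)-(+)-verbenone; 2 allyltrimethylsilane; 3 chloromethyl phenyl sulfide
Product: 6 2α-chloro-4,4,10β-trimethyl-9α-[(phenylthio)methyl]-5α-decalin-8-one, via titanium enolate 4 (not isolated), via cyclobutyl keto sulfide 5 (not isolated)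
Conditions: 2 (1.3 equiv), TiCl4 (1.5 equiv), CH2Cl2, −78 °C; then 3 (1.2 equiv), −78 → −30 °C; then 0 → 25 °C; aq. NaHCO3
Reagents that add atoms: titanium tetrachloride, Cl[Ti](Cl)(Cl)Cl (delivers the chloride at C2)
Why: Proposed new method: TiCl4 activates the enone of 1 for Hosomi–Sakurai conjugate allylation (bond C1–C10), the titanium enolate 4 is alkylated at C9 by the thionium ion that TiCl4 generates from 3 (returning TiCl4), and on warming the Lewis acid heterolyses the strained cyclobutane bond C4–C7 of ketone 5, which lies α to the C8 carbonyl, to a C7=C8 titanium enolate and a tertiary C4 cation that the pendant terminal alkene captures (bond C3–C4) with chloride return from titanium to C2. The closest known reaction types are the Sakurai allylation of 3-methylcycloalkenones, the Lewis acid α-phenylthiomethylation of enol derivatives with chloromethyl phenyl sulfide, the SnCl4-promoted opening of 4-substituted 6,6-dimethylnorpinan-2-ones in which a phenol oxygen traps the same cation to give a trans-fused pyran, and the TiCl4-mediated addition of tertiary alkyl chlorides across terminal alkenes; new are their union in one flask and the alkene as the trap. Ring A closes by a 6-endo-trig cation–olefin cyclisation through a chair, while the temporary four-membered ring is opened and leaves ring B as a cyclohexanone enolate that is protonated on work-up. C10 is set by attack of the allylsilane on the enone face anti to the gem-dimethyl bridge, C5 is the bridgehead bought with 1, and since the allyl chain (α at C10) and the cationic C4 (β at C5) then lie on opposite faces the ring fusion can only close trans; C9 (alkylated anti to the bridge, lost as a stereocentre in step 2) and C2 (equatorial chloride expected because both axial methyl groups shield the β face, chlorine removed in step 4) are of no consequence. The step needs conjugate allylation and C9 alkylation to be complete before ring opening, which the substrate secures because the cyclobutane should survive TiCl4 at −78 °C and the bridgehead C7 cannot enolise so that only C9 reacts, and it needs cyclisation to win over proton loss from the cation, which is favoured by the chair-like trans-diequatorial reach of the alkene and by the reversibility of proton loss under the acidic conditions.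

Step 2
Reactants: 6 2α-chloro-4,4,10β-trimethyl-9α-[(phenylthio)methyl]-5α-decalin-8-one
Product: 8 2α-chloro-4,4,10β-trimethyl-9-methylene-5α-decalin-8-one, via keto sulfoxide 7 (not isolated)
Conditions: NaIO4, MeOH/H2O, 0 → 25 °C; then toluene, CaCO3, 110 °C
Reagents that add atoms: none
Why: Periodate oxidation to the sulfoxide followed by thermal syn-elimination (sulfoxide pyrolysis) can only engage the C9 hydrogen and so should give the exocyclic enone regiospecifically, C9 becoming sp2 and the quaternary C10 preventing any double-bond migration.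

Step 3
Reactants: 8 2α-chloro-4,4,10β-trimethyl-9-methylene-5α-decalin-8-one; 9 2-[(trimethylsilyl)methyl]allyl acetate
Product: 10 9β-[3-(acetoxymethyl)but-3-enyl]-2α-chloro-4,4,10β-trimethyl-5α-decalin-8-one
Conditions: TiCl4 (1.1 equiv), CH2Cl2, −78 °C; aq. NH4Cl
Reagents that add atoms: none
Why: Hosomi–Sakurai conjugate addition of the 2-substituted allylsilane to the unhindered exocyclic enone terminus forms C11–C12, and protonation of the C8=C9 enolate on the α face (axial, anti to the axial C10 methyl) should give the equatorial 9β side chain, which is also the thermodynamic epimer.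

Step 4
Reactants: 10 9β-[3-(acetoxymethyl)but-3-enyl]-2α-chloro-4,4,10β-trimethyl-5α-decalin-8-one
Product: 11 9β-[3-(acetoxymethyl)but-3-enyl]-4,4,10β-trimethyl-5α-decalin-8-one
Conditions: Bu3SnH (2 equiv), AIBN (0.2 equiv), toluene, 110 °C
Reagents that add atoms: none
Why: Radical chain dehalogenation of the secondary alkyl chloride turns C2 into CH2 without creating a stereocentre, so any C2 epimer converges, and the ketone, acetate and alkene are inert to the stannyl radical chain.

Step 5
Reactants: 11 9β-[3-(acetoxymethyl)but-3-enyl]-4,4,10β-trimethyl-5α-decalin-8-one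
Product: 12 9β-[3-(acetoxymethyl)but-3-enyl]-4,4,10β-trimethyl-8-methylene-5α-decalin
Conditions: Zn, CH2Br2, TiCl4, THF/CH2Cl2, 0 → 25 °C
Reagents that add atoms: dibromomethane, BrCBr
Why: Takai–Lombardo methylenation is non-basic, so the hindered and epimerisable C8 ketone should be converted into the exocyclic alkene (C17) without loss of the C9 configuration or of the acetate.

Step 6
Reactants: 12 9β-[3-(acetoxymethyl)but-3-enyl]-4,4,10β-trimethyl-8-methylene-5α-decalin
Product: 13 8α,17-epoxide of 12 (spiro-oxirane at C8 with oxygen α and CH2 β)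
Conditions: mCPBA (1.05 equiv), NaHCO3, CH2Cl2, 0 °C
Reagents that add atoms: mCPBA, OOC(=O)c1cccc(Cl)c1
Why: Prilezhaev epoxidation should be chemoselective for the electron-rich C8=C17 alkene because the side-chain alkene is deactivated by its allylic acetate, and selective for the α face (oxygen equatorial) because the axial C10 methyl blocks the β face, which sets C8.

Step 7
Reactants: 13 8α,17-epoxide of 12
Product: 14 9β-[3-(hydroxymethyl)but-3-enyl]-4,4,8β,10β-tetramethyl-5α-decalin-8α-ol
Conditions: LiAlH4, THF, 0 → 25 °C; aq. NaOH work-up
Reagents that add atoms: none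
Why: Hydride opens the spiro-epoxide at its primary carbon (SN2 epoxide reduction) to give the 8α tertiary alcohol with the C17 methyl β, and reduces the acetate to the primary alcohol in the same operation.

Step 8
Reactants: 14 9β-[3-(hydroxymethyl)but-3-enyl]-4,4,8β,10β-tetramethyl-5α-decalin-8α-ol
Product: 15 16-O-(tert-butyldimethylsilyl) ether of 14
Conditions: TBSCl, imidazole, CH2Cl2, 0 °C
Reagents that add atoms: TBSCl, CC(C)(C)[Si](C)(C)Cl
Why: Silylation of the primary allylic alcohol is selective over the hindered tertiary 8α-hydroxyl and masks O16 against the base of the next step.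

Step 9
Reactants: 15 16-O-(tert-butyldimethylsilyl) ether of 14; 16 allyl bromide
Product: 17 8α-allyl ether of 15
Conditions: KH, THF, 0 °C; then 16, Bu4NI (5 mol %), 0 → 50 °C
Reagents that add atoms: none
Why: Williamson etherification of the potassium tertiary alkoxide with the reactive allyl bromide installs C15–C14 on the 8α oxygen with retention at C8.

Step 10
Reactants: 17 8α-allyl ether of 15
Product: 18 16-(tert-butyldimethylsilyloxy)-8α,15-epoxylabd-13-ene (ring-cis C13=C14)
Conditions: second-generation Grubbs catalyst (H2IMes)(PCy3)Cl2Ru=CHPh (10 mol %), toluene (2 mM), 80 °C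
Reagents that add atoms: none
Why: Ring-closing metathesis between the allyl ether and the 1,1-disubstituted alkene should close the eight-membered ether, helped by the trans-diequatorial O8/C11 pair on ring B that holds the two chains gauche, and gives the trisubstituted ring-cis alkene with loss of ethene.

Step 11
Reactants: 18 16-(tert-butyldimethylsilyloxy)-8α,15-epoxylabd-13-ene
Product: 19 (13R)-16-(tert-butyldimethylsilyloxy)-8α,15-epoxylabdane
Conditions: H2 (50 bar), [Ir(cod)((S)-tBu-PHOX)]BArF (2 mol %), CH2Cl2, 25 °C (tBu-PHOX = 4-tert-butyl-2-[2-(diphenylphosphino)phenyl]-4,5-dihydrooxazole; BArF = B[3,5-(CF3)2C6H3]4)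
Reagents that add atoms: none
Why: Iridium N,P-ligand catalysed asymmetric hydrogenation of a trisubstituted alkene needs no coordinating group, so C13 is set by catalyst control, the ligand enantiomer being the one that delivers hydrogen to the face giving 13R, and the ring alkene is the only one present.

Step 12
Reactants: 19 (13R)-16-(tert-butyldimethylsilyloxy)-8α,15-epoxylabdane
Product: 21 (13R)-8α,15-epoxylabdan-16-yl acetate (target), via primary alcohol 20 (not isolated)
Conditions: Bu4NF, THF, 25 °C; then Ac2O, pyridine, DMAP (5 mol %), 0 → 25 °C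
Reagents that add atoms: acetic anhydride, CC(=O)OC(C)=O
Why: Fluoride cleaves the silyl ether and the liberated primary alcohol is acetylated in the same flask by DMAP-catalysed acyl transfer, no stereocentre being touched.

**Compound list**

1 | (1R,5R)-(+)-verbenone | CC1=CC(=O)[C@@H]2C[C@H]1C2(C)C | starting material
2 | allyltrimethylsilane | C=CC[Si](C)(C)C | starting material
3 | chloromethyl phenyl sulfide | ClCSc1ccccc1 | starting material
4 | trichlorotitanium enolate of 4-allyl-4,6,6-trimethylbicyclo[3.1.1]heptan-2-one (allyl anti to the gem-dimethyl bridge) | C=CC[C@]1(C)C=C(O[Ti](Cl)(Cl)Cl)[C@@H]2C[C@H]1C2(C)C | intermediate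
5 | 4-allyl-4,6,6-trimethyl-3-[(phenylthio)methyl]bicyclo[3.1.1]heptan-2-one (allyl and CH2SPh anti to the gem-dimethyl bridge) | C=CC[C@]1(C)[C@H](CSc3ccccc3)C(=O)[C@@H]2C[C@H]1C2(C)C | intermediate
6 | 2α-chloro-4,4,10β-trimethyl-9α-[(phenylthio)methyl]-5α-decalin-8-one | O=C1CC[C@H]2C(C)(C)C[C@H](Cl)C[C@]2(C)[C@@H]1CSc3ccccc3 | intermediate
7 | sulfoxide of 6 (sulfur epimers) | O=C1CC[C@H]2C(C)(C)C[C@H](Cl)C[C@]2(C)[C@@H]1CS(=O)c3ccccc3 | intermediate
8 | 2α-chloro-4,4,10β-trimethyl-9-methylene-5α-decalin-8-one | O=C1CC[C@H]2C(C)(C)C[C@H](Cl)C[C@]2(C)C1=C | intermediate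
9 | 2-[(trimethylsilyl)methyl]allyl acetate | CC(=O)OCC(=C)C[Si](C)(C)C | starting material
10 | 9β-[3-(acetoxymethyl)but-3-enyl]-2α-chloro-4,4,10β-trimethyl-5α-decalin-8-one | O=C1CC[C@H]2C(C)(C)C[C@H](Cl)C[C@]2(C)[C@H]1CCC(=C)COC(C)=O | intermediate
11 | 9β-[3-(acetoxymethyl)but-3-enyl]-4,4,10β-trimethyl-5α-decalin-8-one | O=C1CC[C@H]2C(C)(C)CCC[C@]2(C)[C@H]1CCC(=C)COC(C)=O | intermediate
12 | 9β-[3-(acetoxymethyl)but-3-enyl]-4,4,10β-trimethyl-8-methylene-5α-decalin | C=C1CC[C@H]2C(C)(C)CCC[C@]2(C)[C@H]1CCC(=C)COC(C)=O | intermediate
13 | 8α,17-epoxide of 12 (oxygen α, CH2 β) | C1O[C@@]12CC[C@H]3C(C)(C)CCC[C@]3(C)[C@H]2CCC(=C)COC(C)=O | intermediate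
14 | 9β-[3-(hydroxymethyl)but-3-enyl]-4,4,8β,10β-tetramethyl-5α-decalin-8α-ol | C[C@@]1(O)CC[C@H]2C(C)(C)CCC[C@]2(C)[C@H]1CCC(=C)CO | intermediate
15 | 16-O-(tert-butyldimethylsilyl) ether of 14 | C[C@@]1(O)CC[C@H]2C(C)(C)CCC[C@]2(C)[C@H]1CCC(=C)CO[Si](C)(C)C(C)(C)C | intermediate
16 | allyl bromide | C=CCBr | starting material
17 | 8α-allyl ether of 15 | C=CCO[C@]1(C)CC[C@H]2C(C)(C)CCC[C@]2(C)[C@H]1CCC(=C)CO[Si](C)(C)C(C)(C)C | intermediate
18 | 16-(tert-butyldimethylsilyloxy)-8α,15-epoxylabd-13-ene (ring-cis alkene, CIP descriptor E) | CC(C)(C)[Si](C)(C)OC/C1=C/CO[C@]2(C)CC[C@H]3C(C)(C)CCC[C@]3(C)[C@H]2CC1 | intermediate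
19 | (13R)-16-(tert-butyldimethylsilyloxy)-8α,15-epoxylabdane | CC(C)(C)[Si](C)(C)OC[C@H]1CCO[C@]2(C)CC[C@H]3C(C)(C)CCC[C@]3(C)[C@H]2CC1 | intermediate
20 | (13R)-8α,15-epoxylabdan-16-ol | OC[C@H]1CCO[C@]2(C)CC[C@H]3C(C)(C)CCC[C@]3(C)[C@H]2CC1 | intermediate
21 | (5S,8R,9R,10S,13R)-8α,15-epoxylabdan-16-yl acetate | CC(=O)OC[C@H]1CCO[C@]2(C)CC[C@H]3C(C)(C)CCC[C@]3(C)[C@H]2CC1 | target

**Step count and risks**

Total step count: 12. Longest linear sequence: 12 steps (1 → 21); compounds 2, 3, 9 and 16 are bought.

The three steps most likely to fail:

**Step 1 (labelled step).** Several things may go wrong: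
- alkylation of the hindered C9 enolate may lag behind ring opening;
- the tertiary cation may lose a proton (isopropenyl or isopropylidene dienes) or collapse with chloride faster than the monosubstituted alkene captures it;
- the alkene may attack the Lewis acid-activated C8 carbonyl in a Prins-type side reaction.

In each case ring A would not close cleanly. The fallback separates the events into operations of known type; it sets out from 1 and comes back at 6. Sakurai allylation of 1 with 2 (TiCl4, CH2Cl2, −78 °C) and aqueous quench should give 4-allyl-4,6,6-trimethylbicyclo[3.1.1]heptan-2-one F1. Kinetic enolisation (LDA, THF, −78 °C; only C9 can enolise) and silylation (Me3SiCl) give the trimethylsilyl enol ether F2. Lewis acid α-phenylthiomethylation of F2 with 3 (ZnBr2, 10 mol %, CH2Cl2) gives 5 as an isolated compound. Ring opening and cyclisation of 5 is then run on its own with SnCl4 (CH2Cl2, 0 → 25 °C), where acid strength, chloride source and time can be tuned without regard to the earlier events, to reach 6.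

**Step 10.** Intermolecular metathesis (dimers, oligomers) or catalyst decay may outrun the slow closure of an eight-membered ring onto the 1,1-disubstituted alkene. The fallback replaces olefin metathesis by carbonyl coupling; it sets out from 17 and comes back at 18. Ozonolysis of both terminal alkenes of 17 (O3, CH2Cl2/MeOH, −78 °C; Me2S) gives the keto aldehyde F3 (a formylmethyl ether on the 8α oxygen and a C13 ketone). Intramolecular McMurry coupling (TiCl3, Zn–Cu, DME, reflux, slow addition) then forms the same C13=C14 bond and gives 18. The α-oxygen substituents on both carbonyl groups are a known weak point of this coupling.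

**Step 11.** Facial selectivity may be poor if the conformational bias of the fused eight-membered ring opposes or dilutes catalyst control, and the hindered trisubstituted alkene may be reduced slowly. The fallback uses carboxylate-directed instead of non-directed hydrogenation; it sets out from 18 and comes back at 20. Desilylation (Bu4NF, THF) gives the allylic alcohol F4. Oxidation (MnO2, CH2Cl2) gives the enal F5, and Pinnick oxidation (NaClO2, NaH2PO4, 2-methyl-2-butene) gives the α,β-unsaturated acid F6. Hydrogenation with Ru(OAc)2[(R)-BINAP] (H2, MeOH) should give the 13R acid F7; this is a tiglic-acid-type substrate for which ligand control is strong, the ligand hand is assigned by analogy with tiglic acid, and the antipode is used if the sense is reversed. LiAlH4 reduction of F7 gives alcohol 20, which is acetylated as in step 12.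

Further compounds
F1 | step 1 | 4-allyl-4,6,6-trimethylbicyclo[3.1.1]heptan-2-one (allyl anti to the gem-dimethyl bridge) | C=CC[C@]1(C)CC(=O)[C@@H]2C[C@H]1C2(C)C
F2 | step 1 | trimethylsilyl enol ether of F1 (C2=C3 of the bicycle) | C=CC[C@]1(C)C=C(O[Si](C)(C)C)[C@@H]2C[C@H]1C2(C)C
F3 | step 10 | 8α-(2-oxoethoxy)-9β-[4-(tert-butyldimethylsilyloxy)-3-oxobutyl]-4,4,8β,10β-tetramethyl-5α-decalin | O=CCO[C@]1(C)CC[C@H]2C(C)(C)CCC[C@]2(C)[C@H]1CCC(=O)CO[Si](C)(C)C(C)(C)C
F4 | step 11 | 8α,15-epoxylabd-13-en-16-ol | OC/C1=C/CO[C@]2(C)CC[C@H]3C(C)(C)CCC[C@]3(C)[C@H]2CC1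
F5 | step 11 | 8α,15-epoxylabd-13-en-16-al | O=C/C1=C/CO[C@]2(C)CC[C@H]3C(C)(C)CCC[C@]3(C)[C@H]2CC1
F6 | step 11 | 8α,15-epoxylabd-13-en-16-oic acid | OC(=O)/C1=C/CO[C@]2(C)CC[C@H]3C(C)(C)CCC[C@]3(C)[C@H]2CC1
F7 | step 11 | (13R)-8α,15-epoxylabdan-16-oic acid | OC(=O)[C@H]1CCO[C@]2(C)CC[C@H]3C(C)(C)CCC[C@]3(C)[C@H]2CC1
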